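Assumption: positions carry serrulatane numbers (C1 = ArCH(CH3), C3 = CHOAc, C4 = ArCH bearing the side chain, C11 = side-chain CH(CH3), C19 = CO2H). The SMILES reads as (1R,3R,4S,11S), so C3-O is cis to the C4 side chain and C1-CH3 is trans to both.

**Retrosynthetic overview**
1. End game: the C3 acetate, the free catechol (from MOM ethers) and the C19 acid (MOM-directed ortho-lithiation, then CO2) come last. The C14 alkene comes from a B-alkyl Suzuki coupling on a C12 handle.
2. Ring B is the only ring made (aromatic ring A is bought as isovanillin). It is closed at C1–C8a by a 6-exo Heck reaction, and C1 is then set by OH-directed hydrogenation.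
3. C2–C3: Brown allylation of the α-aryl aldehyde sets C3.
4. Key C4–C11 bond: intermolecular enamine-catalysed Michael addition of propanal to the aryl nitroalkene sets C4 and C11. CH2NO2 becomes C3 and CHO becomes C12.
5. Nitroalkene: from isovanillin by bromination, methyl-to-MOM exchange and Henry condensation.

**Route**

Step 1
Reactants: 1 isovanillin (3-hydroxy-4-methoxybenzaldehyde)
Product: 2 2-bromo-3-hydroxy-4-methoxybenzaldehyde
Conditions: Br2, NaOAc, Fe powder (cat.), AcOH, rt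
Reagents that add atoms: bromine BrBr
Why: Electrophilic aromatic bromination, in which the free phenol directs ortho and these buffered conditions are the standard entry to the 2-bromo isomer, placing the halogen on the future C8a.

Step 2
Reactants: 2 2-bromo-3-hydroxy-4-methoxybenzaldehyde
Product: 3 2-bromo-3,4-dihydroxybenzaldehyde
Conditions: BBr3, CH2Cl2, −78 °C to rt; H2O
Reagents that add atoms: none
Why: Lewis-acid aryl methyl ether cleavage, done early so that no harsh demethylation is needed once the alkene and acetate are present.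

Step 3
Reactants: 3 2-bromo-3,4-dihydroxybenzaldehyde
Product: 4 2-bromo-3,4-bis(methoxymethoxy)benzaldehyde
Conditions: MOMCl, i-Pr2NEt, CH2Cl2, 0 °C to rt
Reagents that add atoms: chloromethyl methyl ether COCCl
Why: MOM protection (O-alkylation of the phenols) gives ethers that are stable to base, hydride and palladium, direct the later lithiation and are removed under mild conditions.

Step 4
Reactants: 4 2-bromo-3,4-bis(methoxymethoxy)benzaldehyde
Product: 5 2-bromo-3,4-bis(methoxymethoxy)-1-[(E)-2-nitroethenyl]benzene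
Conditions: MeNO2 (solvent), NH4OAc (0.5 equiv), 95 °C
Reagents that add atoms: nitromethane C[N+](=O)[O-]
Why: Henry (nitroaldol) condensation with in situ dehydration gives the conjugated (E)-nitroalkene under nearly neutral conditions that MOM ethers tolerate.

Step 5
Reactants: 5 2-bromo-3,4-bis(methoxymethoxy)-1-[(E)-2-nitroethenyl]benzene; 6 propanal
Product: 8 (2R,3S)-3-[2-bromo-3,4-bis(methoxymethoxy)phenyl]-2-methyl-4-nitrobutan-1-ol, via Michael adduct aldehyde 7 (not isolated)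
Conditions: (S)-α,α-diphenylprolinol trimethylsilyl ether (10 mol %), 4-nitrophenol (10 mol %), toluene, 0 °C to rt; then MeOH, NaBH4, 0 °C
Reagents that add atoms: propanal (6) CCC=O
Why: In this Hayashi–Jørgensen enamine Michael addition the E-enamine of propanal attacks the nitroalkene through the synclinal transition state on the face away from the CPh2OTMS group and gives the syn (2R,3S) adduct (C11 and C4 of the target, 11S and 4S once CIP ranks change), and immediate NaBH4 reduction freezes the epimerisable α-centre.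

Step 6
Reactants: 8 (2R,3S)-3-[2-bromo-3,4-bis(methoxymethoxy)phenyl]-2-methyl-4-nitrobutan-1-ol
Product: 9 (2R,3S)-3-[2-bromo-3,4-bis(methoxymethoxy)phenyl]-2-methyl-4-nitrobutyl pivalate
Conditions: PivCl, pyridine, CH2Cl2, 0 °C to rt
Reagents that add atoms: pivaloyl chloride CC(C)(C)C(=O)Cl
Why: Simple O-acylation, in which pyridine is too weak a base to form the nitronate and the pivalate is orthogonal to the later silyl ether.

Step 7
Reactants: 9 (2R,3S)-3-[2-bromo-3,4-bis(methoxymethoxy)phenyl]-2-methyl-4-nitrobutyl pivalate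
Product: 10 (2S,3R)-2-[2-bromo-3,4-bis(methoxymethoxy)phenyl]-3-methyl-4-(pivaloyloxy)butanoic acid
Conditions: NaNO2, AcOH, DMSO, 35 °C
Reagents that add atoms: sodium nitrite [Na+].[O-]N=O; water O
Why: Nef-type oxidation of a primary nitroalkane (nitrosation to the nitrolic acid, Mioskowski conditions) gives the acid without a strong base, so the α-aryl centre C4 is kept.

Step 8
Reactants: 10 (2S,3R)-2-[2-bromo-3,4-bis(methoxymethoxy)phenyl]-3-methyl-4-(pivaloyloxy)butanoic acid
Product: 11 (2R,3S)-3-[2-bromo-3,4-bis(methoxymethoxy)phenyl]-4-hydroxy-2-methylbutyl pivalate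
Conditions: BH3·THF, THF, 0 °C to rt; H2O
Reagents that add atoms: none
Why: Chemoselective borane reduction takes the carboxylic acid much faster than the hindered pivalate and leaves the aryl bromide and MOM ethers alone.

Step 9
Reactants: 11 (2R,3S)-3-[2-bromo-3,4-bis(methoxymethoxy)phenyl]-4-hydroxy-2-methylbutyl pivalate
Product: 12 (2R,3S)-3-[2-bromo-3,4-bis(methoxymethoxy)phenyl]-2-methyl-4-oxobutyl pivalate
Conditions: Dess–Martin periodinane, NaHCO3, CH2Cl2, 0 °C to rt (used crude at once)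
Reagents that add atoms: none
Why: Dess–Martin oxidation is neutral and fast, so the α-aryl aldehyde is obtained without epimerisation at C4.

Step 10
Reactants: 12 (2R,3S)-3-[2-bromo-3,4-bis(methoxymethoxy)phenyl]-2-methyl-4-oxobutyl pivalate; 13 (+)-B-allyldiisopinocampheylborane, (+)-Ipc2B(allyl), derived from (−)-α-pinene
Product: 15 (2R,3S,4R)-3-[2-bromo-3,4-bis(methoxymethoxy)phenyl]-4-hydroxy-2-methylhept-6-en-1-yl pivalate, via borinate ester 14 (not isolated)
Conditions: 13, Et2O, −78 °C; then 3 M NaOH, 30 % H2O2, 0 °C to rt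
Reagents that add atoms: (+)-Ipc2B(allyl) (13) C=CCB([C@H]1C[C@H]2C[C@@H]([C@@H]1C)C2(C)C)[C@H]1C[C@H]2C[C@@H]([C@@H]1C)C2(C)C
Why: In this Brown allylation the closed chair transition state is under reagent control of the isopinocampheyl groups, so this borane enantiomer gives the 4R carbinol (C3 R) for an aldehyde whose α-carbon outranks allyl, and the base-free −78 °C conditions spare C4.

Step 11
Reactants: 15 (2R,3S,4R)-3-[2-bromo-3,4-bis(methoxymethoxy)phenyl]-4-hydroxy-2-methylhept-6-en-1-yl pivalate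
Product: 16 (2R)-2-[(1S,2R)-2-hydroxy-5,6-bis(methoxymethoxy)-4-methylidene-1,2,3,4-tetrahydronaphthalen-1-yl]propyl pivalate
Conditions: Pd(OAc)2 (10 mol %), P(o-tol)3 (25 mol %), Et3N, MeCN, 90 °C (sealed)
Reagents that add atoms: none
Why: Intramolecular Mizoroki–Heck reaction, in which the bromide fixes the closure site at C8a, 6-exo-trig carbopalladation forms C1–C8a and the only β-hydrogen (C1-H) is lost to give the exocyclic alkene.

Step 12
Reactants: 16 (2R)-2-[(1S,2R)-2-hydroxy-5,6-bis(methoxymethoxy)-4-methylidene-1,2,3,4-tetrahydronaphthalen-1-yl]propyl pivalate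
Product: 17 (2R)-2-[(1S,2R,4R)-2-hydroxy-5,6-bis(methoxymethoxy)-4-methyl-1,2,3,4-tetrahydronaphthalen-1-yl]propyl pivalate
Conditions: [Ir(cod)(PCy3)(py)]PF6 (5 mol %), H2 (1 atm), CH2Cl2, 0 °C to rt
Reagents that add atoms: none
Why: In this hydroxyl-directed homogeneous hydrogenation the cationic iridium complex binds the C3-OH and delivers H2 to the alkene face syn to it, so C1-H ends cis and C1-CH3 trans to the hydroxyl (1R), with the methyl pseudo-axial and clear of the peri OMOM group.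

Step 13
Reactants: 17 (2R)-2-[(1S,2R,4R)-2-hydroxy-5,6-bis(methoxymethoxy)-4-methyl-1,2,3,4-tetrahydronaphthalen-1-yl]propyl pivalate
Product: 18 (2R)-2-[(1S,2R,4R)-2-(tert-butyldimethylsilyloxy)-5,6-bis(methoxymethoxy)-4-methyl-1,2,3,4-tetrahydronaphthalen-1-yl]propyl pivalate
Conditions: TBSCl, imidazole, DMF, 40 °C
Reagents that add atoms: tert-butyldimethylsilyl chloride CC(C)(C)[Si](C)(C)Cl
Why: Standard silylation of the equatorial secondary alcohol masks C3-OH against the oxidation, ylide and organolithium steps that follow.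

Step 14
Reactants: 18 (2R)-2-[(1S,2R,4R)-2-(tert-butyldimethylsilyloxy)-5,6-bis(methoxymethoxy)-4-methyl-1,2,3,4-tetrahydronaphthalen-1-yl]propyl pivalate
Product: 19 (2R)-2-[(1S,2R,4R)-2-(tert-butyldimethylsilyloxy)-5,6-bis(methoxymethoxy)-4-methyl-1,2,3,4-tetrahydronaphthalen-1-yl]propan-1-ol
Conditions: i-Bu2AlH (2.5 equiv), CH2Cl2, −78 °C; aqueous work-up
Reagents that add atoms: none
Why: Reductive ester cleavage removes only the pivalate, since the silyl and MOM ethers are inert to i-Bu2AlH at −78 °C.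

Step 15
Reactants: 19 (2R)-2-[(1S,2R,4R)-2-(tert-butyldimethylsilyloxy)-5,6-bis(methoxymethoxy)-4-methyl-1,2,3,4-tetrahydronaphthalen-1-yl]propan-1-ol
Product: 20 (2R)-2-[(1S,2R,4R)-2-(tert-butyldimethylsilyloxy)-5,6-bis(methoxymethoxy)-4-methyl-1,2,3,4-tetrahydronaphthalen-1-yl]propanal
Conditions: Dess–Martin periodinane, NaHCO3, CH2Cl2, 0 °C
Reagents that add atoms: none
Why: Dess–Martin oxidation gives the α-branched aldehyde under neutral conditions that do not touch C11.

Step 16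
Reactants: 20 (2R)-2-[(1S,2R,4R)-2-(tert-butyldimethylsilyloxy)-5,6-bis(methoxymethoxy)-4-methyl-1,2,3,4-tetrahydronaphthalen-1-yl]propanal
Product: 21 tert-butyl{[(1S,2R,4R)-1-[(2S)-but-3-en-2-yl]-5,6-bis(methoxymethoxy)-4-methyl-1,2,3,4-tetrahydronaphthalen-2-yl]oxy}dimethylsilane
Conditions: Ph3PCH3Br, KOt-Bu (slightly less than the salt), THF, 0 °C; then 20, −78 °C to 0 °C
Reagents that add atoms: methyltriphenylphosphonium bromide C[P+](c1ccccc1)(c1ccccc1)c1ccccc1.[Br-]
Why: Wittig methylenation adds C13, and with no excess base at low temperature the ylide adds faster than C11 can enolise.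

Step 17
Reactants: 21 tert-butyl{[(1S,2R,4R)-1-[(2S)-but-3-en-2-yl]-5,6-bis(methoxymethoxy)-4-methyl-1,2,3,4-tetrahydronaphthalen-2-yl]oxy}dimethylsilane; 22 1-bromo-2-methylprop-1-ene
Product: 24 tert-butyl{[(1S,2R,4R)-5,6-bis(methoxymethoxy)-4-methyl-1-[(2S)-6-methylhept-5-en-2-yl]-1,2,3,4-tetrahydronaphthalen-2-yl]oxy}dimethylsilane, via B-alkyl-9-BBN adduct 23 (not isolated)
Conditions: 9-BBN-H, THF, rt; then 22, Pd(dppf)Cl2 (5 mol %), 3 M NaOH, THF, 60 °C
Reagents that add atoms: 1-bromo-2-methylprop-1-ene (22) CC(C)=CBr; 9-BBN-H B1C2CCCC1CCC2 (boron of 23 only)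
Why: Anti-Markovnikov hydroboration of the only alkene followed by B-alkyl Suzuki–Miyaura coupling joins C13 to C14 and places the trisubstituted alkene without positional ambiguity.

Step 18
Reactants: 24 tert-butyl{[(1S,2R,4R)-5,6-bis(methoxymethoxy)-4-methyl-1-[(2S)-6-methylhept-5-en-2-yl]-1,2,3,4-tetrahydronaphthalen-2-yl]oxy}dimethylsilane
Product: 26 (5R,7R,8S)-7-(tert-butyldimethylsilyloxy)-3,4-bis(methoxymethoxy)-5-methyl-8-[(2S)-6-methylhept-5-en-2-yl]-5,6,7,8-tetrahydronaphthalene-2-carboxylic acid, via aryllithium 25 (not isolated)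
Conditions: n-BuLi, TMEDA, THF, 0 °C; CO2 (g), −78 °C to rt; 1 M HCl to pH 4, 0 °C
Reagents that add atoms: carbon dioxide O=C=O; n-butyllithium [Li]CCCC (lithium of 25 only)
Why: In this directed ortho-metalation C6-H is the only ring position ortho to an OMOM group, so lithiation and the CO2 quench give the C19 acid regiospecifically while the silyl ether, MOM groups and alkene stay inert.

Step 19
Reactants: 26 (5R,7R,8S)-7-(tert-butyldimethylsilyloxy)-3,4-bis(methoxymethoxy)-5-methyl-8-[(2S)-6-methylhept-5-en-2-yl]-5,6,7,8-tetrahydronaphthalene-2-carboxylic acid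
Product: 27 (5R,7R,8S)-7-hydroxy-3,4-bis(methoxymethoxy)-5-methyl-8-[(2S)-6-methylhept-5-en-2-yl]-5,6,7,8-tetrahydronaphthalene-2-carboxylic acid
Conditions: n-Bu4NF (3 equiv), THF, 45 °C
Reagents that add atoms: none
Why: Fluoride desilylation is driven by the strong Si–F bond and leaves the MOM ethers, alkene and carboxylate untouched.

Step 20
Reactants: 27 (5R,7R,8S)-7-hydroxy-3,4-bis(methoxymethoxy)-5-methyl-8-[(2S)-6-methylhept-5-en-2-yl]-5,6,7,8-tetrahydronaphthalene-2-carboxylic acid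
Product: 29 (5R,7R,8S)-7-acetoxy-3,4-bis(methoxymethoxy)-5-methyl-8-[(2S)-6-methylhept-5-en-2-yl]-5,6,7,8-tetrahydronaphthalene-2-carboxylic acid, via mixed anhydride 28 (not isolated)
Conditions: Ac2O, pyridine, DMAP (cat.), rt; then H2O/THF, rt
Reagents that add atoms: acetic anhydride CC(=O)OC(C)=O
Why: DMAP-catalysed acetylation esterifies C3-OH with retention, and the mixed anhydride formed at the acid is hydrolysed at its unhindered acetyl carbonyl on the aqueous stir.

Step 21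
Reactants: 29 (5R,7R,8S)-7-acetoxy-3,4-bis(methoxymethoxy)-5-methyl-8-[(2S)-6-methylhept-5-en-2-yl]-5,6,7,8-tetrahydronaphthalene-2-carboxylic acid
Product: 30 (5R,7R,8S)-7-acetoxy-3,4-dihydroxy-5-methyl-8-[(2S)-6-methylhept-5-en-2-yl]-5,6,7,8-tetrahydronaphthalene-2-carboxylic acid (target, CNP0201371.1)
Conditions: ZnBr2, n-PrSH, CH2Cl2, 0 °C to rt, 15–30 min
Reagents that add atoms: none
Why: Lewis-acid/thiol transacetalisation moves the two CH2OMe groups onto the thiol within minutes, without a protic acid or a nucleophile strong enough to attack the secondary acetate or the trisubstituted alkene.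

**Compound list**
1 | isovanillin | COc1ccc(C=O)cc1O | starting material
2 | 2-bromo-3-hydroxy-4-methoxybenzaldehyde | COc1ccc(C=O)c(Br)c1O | intermediate
3 | 2-bromo-3,4-dihydroxybenzaldehyde | Oc1ccc(C=O)c(Br)c1O | intermediate
4 | 2-bromo-3,4-bis(methoxymethoxy)benzaldehyde | COCOc1ccc(C=O)c(Br)c1OCOC | intermediate
5 | 2-bromo-3,4-bis(methoxymethoxy)-1-[(E)-2-nitroethenyl]benzene | COCOc1ccc(/C=C/[N+](=O)[O-])c(Br)c1OCOC | intermediate
6 | propanal | CCC=O | starting material
7 | (2R,3S)-3-[2-bromo-3,4-bis(methoxymethoxy)phenyl]-2-methyl-4-nitrobutanal | COCOc1ccc([C@@H](C[N+](=O)[O-])[C@@H](C)C=O)c(Br)c1OCOC | intermediate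
8 | (2R,3S)-3-[2-bromo-3,4-bis(methoxymethoxy)phenyl]-2-methyl-4-nitrobutan-1-ol | COCOc1ccc([C@@H](C[N+](=O)[O-])[C@@H](C)CO)c(Br)c1OCOC | intermediate
9 | (2R,3S)-3-[2-bromo-3,4-bis(methoxymethoxy)phenyl]-2-methyl-4-nitrobutyl pivalate | COCOc1ccc([C@@H](C[N+](=O)[O-])[C@@H](C)COC(=O)C(C)(C)C)c(Br)c1OCOC | intermediate
10 | (2S,3R)-2-[2-bromo-3,4-bis(methoxymethoxy)phenyl]-3-methyl-4-(pivaloyloxy)butanoic acid | COCOc1ccc([C@@H](C(=O)O)[C@@H](C)COC(=O)C(C)(C)C)c(Br)c1OCOC | intermediate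
11 | (2R,3S)-3-[2-bromo-3,4-bis(methoxymethoxy)phenyl]-4-hydroxy-2-methylbutyl pivalate | COCOc1ccc([C@@H](CO)[C@@H](C)COC(=O)C(C)(C)C)c(Br)c1OCOC | intermediate
12 | (2R,3S)-3-[2-bromo-3,4-bis(methoxymethoxy)phenyl]-2-methyl-4-oxobutyl pivalate | COCOc1ccc([C@@H](C=O)[C@@H](C)COC(=O)C(C)(C)C)c(Br)c1OCOC | intermediate
13 | (+)-B-allyldiisopinocampheylborane | C=CCB([C@H]1C[C@H]2C[C@@H]([C@@H]1C)C2(C)C)[C@H]1C[C@H]2C[C@@H]([C@@H]1C)C2(C)C | starting material
14 | diisopinocampheylborinate ester of 15 | COCOc1ccc([C@@H]([C@H](OB([C@H]2C[C@H]3C[C@@H]([C@@H]2C)C3(C)C)[C@H]2C[C@H]3C[C@@H]([C@@H]2C)C3(C)C)CC=C)[C@@H](C)COC(=O)C(C)(C)C)c(Br)c1OCOC | intermediate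
15 | (2R,3S,4R)-3-[2-bromo-3,4-bis(methoxymethoxy)phenyl]-4-hydroxy-2-methylhept-6-en-1-yl pivalate | COCOc1ccc([C@@H]([C@H](O)CC=C)[C@@H](C)COC(=O)C(C)(C)C)c(Br)c1OCOC | intermediate
16 | (2R)-2-[(1S,2R)-2-hydroxy-5,6-bis(methoxymethoxy)-4-methylidene-1,2,3,4-tetrahydronaphthalen-1-yl]propyl pivalate | O[C@@H]1CC(=C)c2c(ccc(OCOC)c2OCOC)[C@@H]1[C@@H](C)COC(=O)C(C)(C)C | intermediate
17 | (2R)-2-[(1S,2R,4R)-2-hydroxy-5,6-bis(methoxymethoxy)-4-methyl-1,2,3,4-tetrahydronaphthalen-1-yl]propyl pivalate | O[C@@H]1C[C@@H](C)c2c(ccc(OCOC)c2OCOC)[C@@H]1[C@@H](C)COC(=O)C(C)(C)C | intermediate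
18 | TBS ether of 17 | CC(C)(C)[Si](C)(C)O[C@@H]1C[C@@H](C)c2c(ccc(OCOC)c2OCOC)[C@@H]1[C@@H](C)COC(=O)C(C)(C)C | intermediate
19 | (2R)-2-[(1S,2R,4R)-2-(tert-butyldimethylsilyloxy)-5,6-bis(methoxymethoxy)-4-methyl-1,2,3,4-tetrahydronaphthalen-1-yl]propan-1-ol | CC(C)(C)[Si](C)(C)O[C@@H]1C[C@@H](C)c2c(ccc(OCOC)c2OCOC)[C@@H]1[C@@H](C)CO | intermediate
20 | (2R)-2-[(1S,2R,4R)-2-(tert-butyldimethylsilyloxy)-5,6-bis(methoxymethoxy)-4-methyl-1,2,3,4-tetrahydronaphthalen-1-yl]propanal | CC(C)(C)[Si](C)(C)O[C@@H]1C[C@@H](C)c2c(ccc(OCOC)c2OCOC)[C@@H]1[C@@H](C)C=O | intermediate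
21 | tert-butyl{[(1S,2R,4R)-1-[(2S)-but-3-en-2-yl]-5,6-bis(methoxymethoxy)-4-methyl-1,2,3,4-tetrahydronaphthalen-2-yl]oxy}dimethylsilane | CC(C)(C)[Si](C)(C)O[C@@H]1C[C@@H](C)c2c(ccc(OCOC)c2OCOC)[C@@H]1[C@@H](C)C=C | intermediate
22 | 1-bromo-2-methylprop-1-ene | CC(C)=CBr | starting material
23 | 9-{(3S)-3-[(1S,2R,4R)-2-(tert-butyldimethylsilyloxy)-5,6-bis(methoxymethoxy)-4-methyl-1,2,3,4-tetrahydronaphthalen-1-yl]butyl}-9-borabicyclo[3.3.1]nonane | CC(C)(C)[Si](C)(C)O[C@@H]1C[C@@H](C)c2c(ccc(OCOC)c2OCOC)[C@@H]1[C@@H](C)CCB1C2CCCC1CCC2 | intermediate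
24 | tert-butyl{[(1S,2R,4R)-5,6-bis(methoxymethoxy)-4-methyl-1-[(2S)-6-methylhept-5-en-2-yl]-1,2,3,4-tetrahydronaphthalen-2-yl]oxy}dimethylsilane | CC(C)(C)[Si](C)(C)O[C@@H]1C[C@@H](C)c2c(ccc(OCOC)c2OCOC)[C@@H]1[C@@H](C)CCC=C(C)C | intermediate
25 | C6-lithio derivative of 24 | CC(C)(C)[Si](C)(C)O[C@@H]1C[C@@H](C)c2c(cc([Li])c(OCOC)c2OCOC)[C@@H]1[C@@H](C)CCC=C(C)C | intermediate
26 | (5R,7R,8S)-7-(tert-butyldimethylsilyloxy)-3,4-bis(methoxymethoxy)-5-methyl-8-[(2S)-6-methylhept-5-en-2-yl]-5,6,7,8-tetrahydronaphthalene-2-carboxylic acid | CC(C)(C)[Si](C)(C)O[C@@H]1C[C@@H](C)c2c(cc(C(=O)O)c(OCOC)c2OCOC)[C@@H]1[C@@H](C)CCC=C(C)C | intermediate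
27 | (5R,7R,8S)-7-hydroxy-3,4-bis(methoxymethoxy)-5-methyl-8-[(2S)-6-methylhept-5-en-2-yl]-5,6,7,8-tetrahydronaphthalene-2-carboxylic acid | O[C@@H]1C[C@@H](C)c2c(cc(C(=O)O)c(OCOC)c2OCOC)[C@@H]1[C@@H](C)CCC=C(C)C | intermediate
28 | acetic mixed anhydride of 29 | CC(=O)O[C@@H]1C[C@@H](C)c2c(cc(C(=O)OC(C)=O)c(OCOC)c2OCOC)[C@@H]1[C@@H](C)CCC=C(C)C | intermediate
29 | (5R,7R,8S)-7-acetoxy-3,4-bis(methoxymethoxy)-5-methyl-8-[(2S)-6-methylhept-5-en-2-yl]-5,6,7,8-tetrahydronaphthalene-2-carboxylic acid | CC(=O)O[C@@H]1C[C@@H](C)c2c(cc(C(=O)O)c(OCOC)c2OCOC)[C@@H]1[C@@H](C)CCC=C(C)C | intermediate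
30 | (5R,7R,8S)-7-acetoxy-3,4-dihydroxy-5-methyl-8-[(2S)-6-methylhept-5-en-2-yl]-5,6,7,8-tetrahydronaphthalene-2-carboxylic acid | CC(=O)O[C@@H]1C[C@@H](C)c2c(cc(C(=O)O)c(O)c2O)[C@@H]1[C@@H](C)CCC=C(C)C | target

**Count**
Total steps: 21. Longest linear sequence: 21 steps (1 to 30).

**Three steps most likely to fail**

Step 12 (facial selectivity at C1). The equatorial C3-OH may not override the intrinsic bias of the exocyclic alkene, which would give the C1 epimer. The fallback replaces kinetic control by thermodynamic control. It sets out from 16 and comes back at 19. Compound 16 is silylated (TBSCl, imidazole) to the methylidene silyl ether F1. The alkene is hydroborated and oxidised (9-BBN-H; NaOH, H2O2) to the C20 primary alcohol F2, where either C1 epimer is acceptable. Oxidation with Dess–Martin periodinane and stirring with DBU moves the now epimerisable formyl group into the pseudo-axial position, trans to the C4 side chain and away from the peri OMOM group, giving the trans aldehyde F3. NaBH4 gives the single hydroxymethyl compound F4, and MsCl/Et3N gives the mesylate F5. Excess LiBHEt3 then replaces the mesylate by hydride and cleaves the pivalate in the same operation, arriving at 19.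

Step 11 (Heck closure). The aryl bromide is electron-rich and flanked by two ortho groups, so oxidative addition may be slow, and the palladium hydride may isomerise the alkene or walk to the carbinol. The fallback uses radical chemistry instead of palladium. It sets out from 15 and comes back at 17. Slow addition of (Me3Si)3SiH and AIBN in toluene at 90 °C generates the aryl radical, which closes 6-exo-trig on the terminal alkene. The resulting primary radical takes hydrogen from the silane, so C20 arrives directly as CH3 and one operation replaces steps 11 and 12. The C1 epimers are separated at the stage of 17. No new compound is made (F0).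

Step 21 (MOM removal beside the acetate, alkene and acid). Cleavage of the hindered C8 MOM ether may be incomplete, or the acetate may be lost. The fallback changes the order of events so that the acetate is not present during deprotection. It sets out from 26 and comes back at 30. Aqueous 3 M HCl in THF at 45 °C removes the silyl ether and both MOM ethers at once to give the trihydroxy acid F6. Ac2O/pyridine followed by an aqueous stir gives the triacetate F7. NH4OAc in aqueous MeOH at rt then hydrolyses only the two much more reactive aryl acetates and leaves the secondary C3 acetate, giving 30.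

**Further compounds**
F1 | step 12 | (2R)-2-[(1S,2R)-2-(tert-butyldimethylsilyloxy)-5,6-bis(methoxymethoxy)-4-methylidene-1,2,3,4-tetrahydronaphthalen-1-yl]propyl pivalate | CC(C)(C)[Si](C)(C)O[C@@H]1CC(=C)c2c(ccc(OCOC)c2OCOC)[C@@H]1[C@@H](C)COC(=O)C(C)(C)C
F2 | step 12 | (2R)-2-[(1S,2R)-2-(tert-butyldimethylsilyloxy)-4-(hydroxymethyl)-5,6-bis(methoxymethoxy)-1,2,3,4-tetrahydronaphthalen-1-yl]propyl pivalate (C4 epimers) | CC(C)(C)[Si](C)(C)O[C@@H]1CC(CO)c2c(ccc(OCOC)c2OCOC)[C@@H]1[C@@H](C)COC(=O)C(C)(C)C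
F3 | step 12 | (2R)-2-[(1S,2R,4R)-2-(tert-butyldimethylsilyloxy)-4-formyl-5,6-bis(methoxymethoxy)-1,2,3,4-tetrahydronaphthalen-1-yl]propyl pivalate | CC(C)(C)[Si](C)(C)O[C@@H]1C[C@@H](C=O)c2c(ccc(OCOC)c2OCOC)[C@@H]1[C@@H](C)COC(=O)C(C)(C)C
F4 | step 12 | (2R)-2-[(1S,2R,4R)-2-(tert-butyldimethylsilyloxy)-4-(hydroxymethyl)-5,6-bis(methoxymethoxy)-1,2,3,4-tetrahydronaphthalen-1-yl]propyl pivalate | CC(C)(C)[Si](C)(C)O[C@@H]1C[C@@H](CO)c2c(ccc(OCOC)c2OCOC)[C@@H]1[C@@H](C)COC(=O)C(C)(C)C
F5 | step 12 | (2R)-2-[(1S,2R,4R)-2-(tert-butyldimethylsilyloxy)-4-(methanesulfonyloxymethyl)-5,6-bis(methoxymethoxy)-1,2,3,4-tetrahydronaphthalen-1-yl]propyl pivalate | CC(C)(C)[Si](C)(C)O[C@@H]1C[C@@H](COS(C)(=O)=O)c2c(ccc(OCOC)c2OCOC)[C@@H]1[C@@H](C)COC(=O)C(C)(C)C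
F0 | step 11 | none | none
F6 | step 21 | (5R,7R,8S)-3,4,7-trihydroxy-5-methyl-8-[(2S)-6-methylhept-5-en-2-yl]-5,6,7,8-tetrahydronaphthalene-2-carboxylic acid | O[C@@H]1C[C@@H](C)c2c(cc(C(=O)O)c(O)c2O)[C@@H]1[C@@H](C)CCC=C(C)C
F7 | step 21 | (5R,7R,8S)-3,4,7-triacetoxy-5-methyl-8-[(2S)-6-methylhept-5-en-2-yl]-5,6,7,8-tetrahydronaphthalene-2-carboxylic acid | CC(=O)O[C@@H]1C[C@@H](C)c2c(cc(C(=O)O)c(OC(C)=O)c2OC(C)=O)[C@@H]1[C@@H](C)CCC=C(C)C
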